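**Assumption:** I read the SMILES as a run of 13 CH2 groups between O and the stereocentre, which makes the alkyl group (S)-14-methylhexadecyl. The [C@H] centre is (S) by CIP. It is the same stereocentre as in commercial (S)-2-methylbutyl bromide, so the chiral-pool terminus carries it through unchanged.

## Retrosynthetic overview
- Disconnect the ester O–alkyl bond: the target comes from 2,3-dihydroxybenzoic acid (cheap aromatic feedstock) as its carboxylate, plus a primary alkyl bromide.
- Disconnect the C13–C14 bond of the bromide: (S)-2-methylbutyl Grignard plus the symmetric 1,12-dibromododecane.
- Key step: Cu-catalysed mono-coupling breaks the symmetry of the dibromide and installs the chiral terminus directly from the chiral pool.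
- No ring is formed. The aromatic ring is purchased, and its free catechol is carried through unprotected.

## Route

**Step 1**
Reactants: **1** (S)-1-bromo-2-methylbutane
Product: **2** (S)-2-methylbutylmagnesium bromide
Conditions: Mg turnings (1.2 equiv), I2 (cat.), THF, reflux 1 h, then 0 °C; used as a ~1 M solution
Reagents that add atoms: magnesium, [Mg]
Why: Standard Grignard formation. The stereocentre is β to the C–Mg carbon, so it cannot epimerise and the (S) configuration is retained.

**Step 2**
Reactants: **2** (S)-2-methylbutylmagnesium bromide (1 equiv); **3** 1,12-dibromododecane (3 equiv)
Product: **4** (S)-1-bromo-14-methylhexadecane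
Conditions: Li2CuCl4 (3 mol %), THF, Grignard added by syringe pump over 2 h at –10 °C, then warm to rt, 3 h. Quench with aq. NH4Cl. Remove excess **3** by Kugelrohr distillation or hexane chromatography.
Reagents that add atoms: none (the copper catalyst leaves no atoms in the product)
Why: Proposed new method: none needed, but this is a deliberately bold statistical desymmetrisation. The Grignard is added slowly to excess symmetric dibromide under Kochi/Fouquet–Schlosser Cu-catalysed Kumada coupling, which is selective for primary alkyl bromides, so one C–Br is converted and the other survives. The chiral centre is untouched because it is not at the reacting carbon. The excess dibromide limits bis-coupling and is recoverable.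

**Step 3**
Reactants: **4** (S)-1-bromo-14-methylhexadecane (1 equiv); **5** 2,3-dihydroxybenzoic acid (1.3 equiv)
Product: **6** Gentiside C, (S)-14-methylhexadecyl 2,3-dihydroxybenzoate
Conditions: Cs2CO3 (0.65 equiv), NaI (0.2 equiv), DMF, 60 °C, 16 h, N2. Wash with aq. NaHCO3 to remove excess **5**, then silica chromatography.
Reagents that add atoms: none (all atoms of the product come from 4 and 5)
Why: SN2 alkylation of a carboxylate (cesium effect, Finkelstein assistance from iodide). The base is only enough to form the carboxylate (pKa ~3), not the H-bonded 2-OH or the 3-OH phenoxide (pKa ~10), so the catechol needs no protection. No stereocentre is touched.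

## Checks performed
- Carbon count: 5 (from 2) + 12 (from 3) = 17 carbons in 4, which is Br-(CH2)13-CH(CH3)CH2CH3.
- Step 3 replaces Br with the O-acyl group, giving the target SMILES exactly.
- The Grignard tolerates the alkyl bromide of 3 at –10 °C under Cu catalysis. The free catechol is introduced only in the last step, after all organometallic chemistry.
- The single stereocentre comes from 1 and is never at a reacting carbon or an enolisable position.

## Compound list
1 | (S)-1-bromo-2-methylbutane | CC[C@H](C)CBr | starting material
2 | (S)-2-methylbutylmagnesium bromide | CC[C@H](C)C[Mg]Br | intermediate
3 | 1,12-dibromododecane | BrCCCCCCCCCCCCBr | starting material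
4 | (S)-1-bromo-14-methylhexadecane | CC[C@H](C)CCCCCCCCCCCCCBr | intermediate
5 | 2,3-dihydroxybenzoic acid | OC(=O)c1cccc(O)c1O | starting material
6 | Gentiside C, (S)-14-methylhexadecyl 2,3-dihydroxybenzoate | CC[C@H](C)CCCCCCCCCCCCCOC(=O)c1cccc(O)c1O | target

## Step count
- Total steps: 3
- Longest linear sequence: 3 (1 → 2 → 4 → 6)

## Three steps most likely to fail
1. **Step 2, statistical mono-coupling and separation.**
   - Risks: bis-coupling, or difficulty separating 4 from excess 3.
   - Fallback: couple 2 with the magnesium alkoxide of 12-bromododecan-1-ol under Li2CuCl4. This gives (S)-14-methylhexadecan-1-ol with no statistical step. Esterify it with 5 by DCC/DMAP or EDC coupling, which changes the disconnection to C(O)–O.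
2. **Step 3, chemoselective carboxylate alkylation.**
   - Risks: slow SN2 of a long-chain bromide, competing O-alkylation of the 3-OH, and catechol oxidation.
   - Fallback: use 2,3-dihydroxybenzoic acid as its acetonide (or 2,3-bis-O-benzyl ether). Alkylate it, or esterify the alcohol from fallback 1, then deprotect by acid hydrolysis (or hydrogenolysis for the benzyl ether).
3. **Step 1, Grignard formation from a β-branched primary bromide.**
   - Risk: Wurtz homocoupling lowers the yield of 2.
   - Fallback: skip the Grignard and use Ni-catalysed cross-electrophile coupling (NiI2/bipyridine ligand, Zn, DMA) of 1 directly with 12-bromododecan-1-ol. The resulting alcohol then enters the esterification route of fallback 1.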